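I looked for what stands still.

| setting | ash | flask |
|---|---|---|
| solid substrate | 0.22 M | 0.11 M |
| free catalyst | 12 mM | 12 mM |
| remark | run made earlier |  |
| time |  | 2.0 h |

ash run (percent of the solid substrate charged)

| time / min | catalyst intermediate / % | solid substrate / % | starting material / % | product / % |
|---|---|---|---|---|
| 1.00 | 0.7 | 98.5 | 1.9 | 0 |
| 2.00 | 0.5 | 96.1 | 3.7 | 0 |
| 3.00 | 0.2 | 93.9 | 5.5 | 0 |
| 6.00 | 0.5 | 89.7 | 9.9 | 0.6 |
| 12.0 | 0.1 | 82.7 | 17.0 | 0.7 |

(each reading ± 0.3 percentage points)

- as a solid, counted per litre of solution: solid substrate
- what was read earlier has a scatter of 0.3 percentage points, one standard deviation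
- at the start none of the solid substrate is in solution
- starting material means what is dissolved; the solid is not counted in it

1. where most of what was charged as solid substrate, at 2.0 h is found (product / catalyst intermediate / starting material)
2. the largest share itself, whichever of these holds it, in percent of the solid substrate charged

The decision was whether to keep the flask's charge and time or to cut the charge. In the ash run, c(starting material) rose at 4.03 mM/min over the first 3.00 min, around a mean of 6.05 mM. It rose at 2.60 mM/min between 6.00 min and 12.0 min, around 29.6 mM. A straight line through these two readings reaches zero rate at 72.4 mM, which I called the ceiling, the level of c(starting material) at which solid substrate stops dissolving; it is the solubility as read. The same line gave a filling time of 16.5 min, much shorter than the flask's 2.0 h. The flask's charge of 0.11 M stood above the ceiling, so by this reckoning a reserve of 37.6 mM stayed as solid. The product gain between those two readings, though inside the scatter, would take 4.40 mM if kept up, less than the reserve. So I froze c(starting material) at the ceiling, reckoned a share of 65.9%, and kept the charge and time.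

The forecast named starting material at 50%, from 38% to 62%, below my share, in its words “Starting material therefore holds most”.

The flask gave starting material at 59.7%, which is 65.7 mM, under the ceiling; it had already stood at 58.6% after 1.00 h.

    starting material + free catalyst ⇌ catalyst intermediate (K = 3.20 /M, k = 1700 /M/h)
    catalyst intermediate → free catalyst + product (k = 5.20 /h)
    solid substrate ⇌ starting material, rate k3*(cs3 - [starting material]) while solid is left; crystals form when [starting material] > cs3 (solubility = 0.0660 M, k = 4.20 /h)
    2 free catalyst → spent catalyst (k = 220 /M/h)

For a neighbouring flask with 0.44 M of solid substrate, the time and all else held, the ceiling gives 16.5%. The computed neighbouring flask gave 14.9%.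

Readings and results were computed for an exercise.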